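**Plan**

- Retrosynthesis: remove both MOM ethers; return the C4 ketone to a carbinol; cut O1–C8a and C8–CH2(prenyl) together at an aryne C8a≡C8 of ring A; return both carbinols to a 1,3-diketone and cut C2–C3 (Claisen) into a ring A methyl ketone and a ring B ester; cut the ring B prenyl at C3′–CH2 (Suzuki–Miyaura).
- Enabling feature: in ring A, O1 (on C8a) and the prenyl group (on C8) are ortho neighbours, C8 lies between C8a and the oxygen-bearing C7, and the C2 oxygen sits three atoms from C4a. An aryne C8a≡C8, made from a C8a–F/C8–H pair, can therefore take up O1 and the prenyl carbon in one operation while closing ring C (O1, C2, C3, C4, C4a, C8a).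
- Forward order: rings A and B are bought as benzenes; ring B is prenylated, the chain is joined by Claisen condensation, both carbonyls are reduced, and ring C, the only ring made, is closed in step 6. Oxidation at C4 and MOM removal finish the route.
- Stereochemistry: C2 (S) is set by Noyori asymmetric transfer hydrogenation of the diketone and survives ring closure because its C–O bond is never broken. The C4 carbinol is a temporary oxidation level that tolerates the organolithium and blocks retro-oxa-Michael racemisation; it is erased in step 7.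

Key step: step 6

Remark on the chemistry: the (S,S) catalyst is assigned from its established sense with aryl alkyl ketones (acetophenone gives (S)-1-phenylethanol). The C4 configuration and the 2,4-cis relationship of the intermediate flavan-4-ol follow from this and do not matter for the target.

**Step 1**
Reactants: 1 1-(2-fluoro-4-hydroxyphenyl)ethan-1-one
Product: 2 1-[2-fluoro-4-(methoxymethoxy)phenyl]ethan-1-one
Conditions: MOMCl (1.5 equiv), iPr2NEt (2.0 equiv), CH2Cl2, 0 °C → rt
Reagents that add atoms: chloromethyl methyl ether (MOMCl), COCCl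
Why: O-alkylation of the acidic phenol (MOM protection) should be clean, and the MOM group later acidifies the neighbouring C–H, survives n-BuLi and leaves under mild acid.

**Step 2**
Reactants: 3 methyl 3-bromo-4-hydroxybenzoate
Product: 4 methyl 3-bromo-4-(methoxymethoxy)benzoate
Conditions: MOMCl (1.5 equiv), iPr2NEt (2.0 equiv), CH2Cl2, 0 °C → rt
Reagents that add atoms: chloromethyl methyl ether (MOMCl), COCCl
Why: The same MOM protection of a phenol, here masking the ring B hydroxyl before cross-coupling and enolate chemistry.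

**Step 3**
Reactants: 4 methyl 3-bromo-4-(methoxymethoxy)benzoate
Product: 5 methyl 4-(methoxymethoxy)-3-(3-methylbut-2-en-1-yl)benzoate
Conditions: prenylboronic acid pinacol ester (1.5 equiv), PdCl2(dppf) (5 mol %), K3PO4 (3 equiv), THF/H2O (10:1), 65 °C
Reagents that add atoms: 4,4,5,5-tetramethyl-2-(3-methylbut-2-en-1-yl)-1,3,2-dioxaborolane, CC(C)=CCB1OC(C)(C)C(C)(C)O1
Why: Suzuki–Miyaura coupling of an aryl bromide with a prenyl boronate should deliver the linear prenyl arene by C–C bond formation at the unsubstituted allyl terminus, with ester and MOM ether inert.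

**Step 4**
Reactants: 2 1-[2-fluoro-4-(methoxymethoxy)phenyl]ethan-1-one; 5 methyl 4-(methoxymethoxy)-3-(3-methylbut-2-en-1-yl)benzoate
Product: 6 1-[2-fluoro-4-(methoxymethoxy)phenyl]-3-[4-(methoxymethoxy)-3-(3-methylbut-2-en-1-yl)phenyl]propane-1,3-dione
Conditions: LiHMDS (2.2 equiv), THF, −78 °C; then 5, −78 °C → rt; AcOH quench
Reagents that add atoms: none
Why: Crossed Claisen condensation of the lithium enolate of 2 with the non-enolisable ester 5 forms C2–C3, driven by deprotonation of the product diketone, and at or below room temperature the ortho fluorine should not be displaced.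

**Step 5**
Reactants: 6 1-[2-fluoro-4-(methoxymethoxy)phenyl]-3-[4-(methoxymethoxy)-3-(3-methylbut-2-en-1-yl)phenyl]propane-1,3-dione
Product: 8 (1S,3S)-1-[2-fluoro-4-(methoxymethoxy)phenyl]-3-[4-(methoxymethoxy)-3-(3-methylbut-2-en-1-yl)phenyl]propane-1,3-diol, via hydroxy ketone 7 (not isolated)
Conditions: RuCl[(S,S)-TsDPEN](p-cymene) (2 mol %), HCO2H/Et3N (5:2), DMF, 40 °C
Reagents that add atoms: none
Why: Noyori asymmetric transfer hydrogenation reduces each aryl ketone under catalyst control with the same facial sense as acetophenone, so the anti (1S,3S) diol should form whichever carbonyl reacts first, with the future C2 set as S and the prenyl olefin and MOM ethers untouched.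

**Step 6**
Reactants: 8 (1S,3S)-1-[2-fluoro-4-(methoxymethoxy)phenyl]-3-[4-(methoxymethoxy)-3-(3-methylbut-2-en-1-yl)phenyl]propane-1,3-diol
Product: 12 (2S,4S)-7-(methoxymethoxy)-2-[4-(methoxymethoxy)-3-(3-methylbut-2-en-1-yl)phenyl]-8-(3-methylbut-2-en-1-yl)chroman-4-ol, via trilithiated diol 9 (not isolated), via tethered aryne 10 (not isolated), via 8-lithiochromanolate 11 (not isolated)
Conditions: n-BuLi (3.05 equiv), THF (0.02 M), −78 °C, 1 h; −78 → 0 °C, 1 h; then CuBr·SMe2 (20 mol %), prenyl bromide (1.3 equiv), −78 → 0 °C; H2O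
Reagents that add atoms: 1-bromo-3-methylbut-2-ene (prenyl bromide), CC(C)=CCBr
Why: Two equivalents of n-BuLi form the dialkoxide and the third removes the only arene proton flanked by F and OMOM (the future C8) to give 9, which on warming loses LiF to aryne 10 (C8a≡C8); the C2 alkoxide adds to C8a, and the resulting C8 aryllithium 11, held between O1 and the OMOM oxygen, is transmetalated to copper and alkylated by prenyl bromide at its primary carbon. The closest known reaction type is the benzyne-mediated cyclization–functionalization sequence, in which a tethered heteroatom nucleophile closes onto an aryne made by ortho-metalation and halide loss and the new aryl-metal is trapped by a carbon electrophile, combined with the standard copper-mediated prenylation of ortho-lithiated aryl MOM ethers. Ring C closes in the 6-exo-dig mode, the oxygen attacking through the in-plane orbital the aryne carbon next to the tether-bearing C4a. No stereocenter is created: C2 keeps its S configuration because its C–O bond is never broken (that oxygen becomes O1), and C4 is a spectator alkoxide. The step needs oxygen at C8a and carbon at C8, and this is secured twice: the three-atom tether can reach only C8a (attack at C8 would need a meta-bridged ring, and the C4 alkoxide can form no viable ring), and the C7 OMOM group polarises the aryne as in 3-alkoxyarynes, so the nucleophile enters meta and the carbanion develops ortho to that oxygen. Chemoselectivity rests on stoichiometry and temperature: the base is consumed at −78 °C before the aryne appears, so ring B and the allylic positions are not metalated and no alkyllithium is left to add to 10, while high dilution favours ring closure over attack of 9 on 10.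

**Step 7**
Reactants: 12 (2S,4S)-7-(methoxymethoxy)-2-[4-(methoxymethoxy)-3-(3-methylbut-2-en-1-yl)phenyl]-8-(3-methylbut-2-en-1-yl)chroman-4-ol
Product: 13 (2S)-7-(methoxymethoxy)-2-[4-(methoxymethoxy)-3-(3-methylbut-2-en-1-yl)phenyl]-8-(3-methylbut-2-en-1-yl)chroman-4-one
Conditions: DMP (1.3 equiv), pyridine (3 equiv), CH2Cl2, 0 °C → rt
Reagents that add atoms: none
Why: Dess–Martin oxidation of the benzylic secondary alcohol under buffered, non-basic conditions should give the flavanone without touching the olefins or MOM ethers and without opening ring C, so C2 stays S.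

**Step 8**
Reactants: 13 (2S)-7-(methoxymethoxy)-2-[4-(methoxymethoxy)-3-(3-methylbut-2-en-1-yl)phenyl]-8-(3-methylbut-2-en-1-yl)chroman-4-one
Product: 14 glabrol, (2S)-7-hydroxy-2-[4-hydroxy-3-(3-methylbut-2-en-1-yl)phenyl]-8-(3-methylbut-2-en-1-yl)chroman-4-one
Conditions: HCl (1.25 M in MeOH), THF, 25 → 40 °C
Reagents that add atoms: none
Why: Acid-catalysed acetal exchange with methanol removes both MOM groups under mild conditions precedented for ortho-prenyl phenols, and the absence of base avoids ring-opening racemisation of the 4′-hydroxyflavanone.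

**Compound list**

1 | 1-(2-fluoro-4-hydroxyphenyl)ethan-1-one | CC(=O)c1ccc(O)cc1F | starting material
2 | 1-[2-fluoro-4-(methoxymethoxy)phenyl]ethan-1-one | CC(=O)c1ccc(OCOC)cc1F | intermediate
3 | methyl 3-bromo-4-hydroxybenzoate | COC(=O)c1ccc(O)c(Br)c1 | starting material
4 | methyl 3-bromo-4-(methoxymethoxy)benzoate | COCOc1ccc(C(=O)OC)cc1Br | intermediate
5 | methyl 4-(methoxymethoxy)-3-(3-methylbut-2-en-1-yl)benzoate | COCOc1ccc(C(=O)OC)cc1CC=C(C)C | intermediate
6 | 1-[2-fluoro-4-(methoxymethoxy)phenyl]-3-[4-(methoxymethoxy)-3-(3-methylbut-2-en-1-yl)phenyl]propane-1,3-dione (largely enolised) | COCOc1ccc(C(=O)CC(=O)c2ccc(OCOC)c(CC=C(C)C)c2)c(F)c1 | intermediate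
7 | (3S)-3-[2-fluoro-4-(methoxymethoxy)phenyl]-3-hydroxy-1-[4-(methoxymethoxy)-3-(3-methylbut-2-en-1-yl)phenyl]propan-1-one | COCOc1ccc([C@@H](O)CC(=O)c2ccc(OCOC)c(CC=C(C)C)c2)c(F)c1 | intermediate
8 | (1S,3S)-1-[2-fluoro-4-(methoxymethoxy)phenyl]-3-[4-(methoxymethoxy)-3-(3-methylbut-2-en-1-yl)phenyl]propane-1,3-diol (anti) | COCOc1ccc([C@@H](O)C[C@H](O)c2ccc(OCOC)c(CC=C(C)C)c2)c(F)c1 | intermediate
9 | dilithium dialkoxide of 8, lithiated at the ring A carbon between F and OMOM | COCOc1ccc([C@@H](O[Li])C[C@H](O[Li])c2ccc(OCOC)c(CC=C(C)C)c2)c(F)c1[Li] | intermediate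
10 | aryne from 9 by loss of LiF (triple bond between the former C–F and C–Li carbons), dilithium dialkoxide | COCOC1=CC=C([C@@H](O[Li])C[C@H](O[Li])c2ccc(OCOC)c(CC=C(C)C)c2)C#C1 | intermediate
11 | lithium (2S,4S)-8-lithio-7-(methoxymethoxy)-2-[4-(methoxymethoxy)-3-(3-methylbut-2-en-1-yl)phenyl]chroman-4-olate | CC(C)=CCc1cc([C@@H]2C[C@H](O[Li])c3ccc(OCOC)c([Li])c3O2)ccc1OCOC | intermediate
12 | (2S,4S)-7-(methoxymethoxy)-2-[4-(methoxymethoxy)-3-(3-methylbut-2-en-1-yl)phenyl]-8-(3-methylbut-2-en-1-yl)chroman-4-ol (2,4-cis) | CC(C)=CCc1cc([C@@H]2C[C@H](O)c3ccc(OCOC)c(CC=C(C)C)c3O2)ccc1OCOC | intermediate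
13 | (2S)-7-(methoxymethoxy)-2-[4-(methoxymethoxy)-3-(3-methylbut-2-en-1-yl)phenyl]-8-(3-methylbut-2-en-1-yl)chroman-4-one | CC(C)=CCc1cc([C@@H]2CC(=O)c3ccc(OCOC)c(CC=C(C)C)c3O2)ccc1OCOC | intermediate
14 | glabrol, (2S)-7-hydroxy-2-[4-hydroxy-3-(3-methylbut-2-en-1-yl)phenyl]-8-(3-methylbut-2-en-1-yl)chroman-4-one | CC(C)=CCc1cc([C@@H]2CC(=O)c3ccc(O)c(CC=C(C)C)c3O2)ccc1O | target

**Totals**

Total step count: 8. Longest linear sequence: 7 steps (3 → 4 → 5 → 6 → 8 → 12 → 13 → 14).

**Steps most likely to fail**

Step 6. The aryne may be intercepted intermolecularly by still-unreacted aryllithium before the alkoxide closes the ring, or the C8 aryllithium may be protonated before alkylation. The fallback separates the two bond formations and avoids the aryne. Diol 8 is heated with KOtBu in DMF (80–100 °C), so the C2 alkoxide displaces fluoride by intramolecular nucleophilic aromatic substitution (6-exo), giving (2S,4S)-7-(methoxymethoxy)-2-[4-(methoxymethoxy)-3-(3-methylbut-2-en-1-yl)phenyl]chroman-4-ol F1. Directed ortho-metalation of this compound with n-BuLi (2.2 equiv, THF, 0 °C) should occur at C8, the position flanked by O1 and OMOM, giving 11, and CuBr·SMe2/prenyl bromide then returns to the route at 12.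

Step 5. Transfer hydrogenation may stall on the strongly enolised, electron-rich diketone, or stereocontrol may erode in the second reduction. The fallback sets C2 by C–C bond formation instead:
- Ester 5 is reduced with LiAlH4 to [4-(methoxymethoxy)-3-(3-methylbut-2-en-1-yl)phenyl]methanol F2, which is oxidised with MnO2 to 4-(methoxymethoxy)-3-(3-methylbut-2-en-1-yl)benzaldehyde F3.
- Ketone 2 is converted with TMSOTf/Et3N into {1-[2-fluoro-4-(methoxymethoxy)phenyl]ethenyl}oxy(trimethyl)silane F4.
- A catalytic enantioselective Mukaiyama aldol addition (SiCl4, chiral bisphosphoramide Lewis base, iPr2NEt, CH2Cl2, −78 °C, with the catalyst enantiomer chosen to give the S carbinol) joins F3 and F4 to (3S)-1-[2-fluoro-4-(methoxymethoxy)phenyl]-3-hydroxy-3-[4-(methoxymethoxy)-3-(3-methylbut-2-en-1-yl)phenyl]propan-1-one F5.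
- Hydroxyl-directed Evans–Saksena reduction with Me4NBH(OAc)3 gives the anti diol and returns to the route at 8.

Step 8. Under protic acid the liberated ortho-phenols may cyclise onto the prenyl groups (chroman formation), and ring C may open and re-close with loss of configuration at C2. The fallback replaces protic solvolysis with a non-protic silyl exchange. Compound 13 is treated with TMSOTf and 2,2′-bipyridyl in MeCN at 0 °C, converting both aryl MOM ethers into aryl silyl ethers and giving (2S)-8-(3-methylbut-2-en-1-yl)-2-[3-(3-methylbut-2-en-1-yl)-4-(trimethylsilyloxy)phenyl]-7-(trimethylsilyloxy)chroman-4-one F6. Adding water at room temperature hydrolyses the silyl ethers at near-neutral pH and returns to the route at 14.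

**Further compounds**

F1 | step 6 | (2S,4S)-7-(methoxymethoxy)-2-[4-(methoxymethoxy)-3-(3-methylbut-2-en-1-yl)phenyl]chroman-4-ol | CC(C)=CCc1cc([C@@H]2C[C@H](O)c3ccc(OCOC)cc3O2)ccc1OCOC
F2 | step 5 | [4-(methoxymethoxy)-3-(3-methylbut-2-en-1-yl)phenyl]methanol | COCOc1ccc(CO)cc1CC=C(C)C
F3 | step 5 | 4-(methoxymethoxy)-3-(3-methylbut-2-en-1-yl)benzaldehyde | COCOc1ccc(C=O)cc1CC=C(C)C
F4 | step 5 | {1-[2-fluoro-4-(methoxymethoxy)phenyl]ethenyl}oxy(trimethyl)silane | COCOc1ccc(C(=C)O[Si](C)(C)C)c(F)c1
F5 | step 5 | (3S)-1-[2-fluoro-4-(methoxymethoxy)phenyl]-3-hydroxy-3-[4-(methoxymethoxy)-3-(3-methylbut-2-en-1-yl)phenyl]propan-1-one | COCOc1ccc(C(=O)C[C@H](O)c2ccc(OCOC)c(CC=C(C)C)c2)c(F)c1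
F6 | step 8 | (2S)-8-(3-methylbut-2-en-1-yl)-2-[3-(3-methylbut-2-en-1-yl)-4-(trimethylsilyloxy)phenyl]-7-(trimethylsilyloxy)chroman-4-one | CC(C)=CCc1cc([C@@H]2CC(=O)c3ccc(O[Si](C)(C)C)c(CC=C(C)C)c3O2)ccc1O[Si](C)(C)C
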